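A direct plan would take both halves from apigenin (A1): O7-methylation to genkwanin (A2) and O4'-benzylation to A3 for the upper unit, O7-benzylation to A4 for the lower unit.
A3 and A4 would then be joined at C6–O by an oxidative C–H/O–H coupling (an aryl(mesityl)iodonium at C6 of A3, then copper-catalysed transfer of the phenoxide of A4) to give the dibenzyl biflavone A5, and hydrogenolysis would free the target.
Weakest steps: (1) the late diaryl ether coupling would rest on a reaction with no precedent on a flavone; it would have to choose C6 over C8 and outrun oxidation of the free phenol of A4 and mesityl transfer, and it would be tried on the two most advanced intermediates.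
(2) The mono-alkylations of A1 (O7 against O4', needed twice) would rest on a small acidity gap and would give mixtures in steps that build no skeleton.
(3) The last hydrogenolysis would put the C2=C3 bonds of a poorly soluble biflavone at risk, and since both ring systems are inherited from A1 the plan would have no second access to the hindered C6–O bond.

**Retrosynthetic overview** (unit 1 = the 7-methoxyflavone with rings A1, C1, B1; unit 2 = the apigenin unit with rings A2, C2, B2)
Each γ-pyranone ring (C1 and C2) is cut at C8a–O1, C4a–C4 and O1–C2, which leads back to an aryne at C4a≡C8a and an arylpropiolic acid; the C5 oxygen beside the aryne bond steers the oxygen to C8a and the acyl carbon to C4a.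
The hindered C6–O–C4' diaryl ether is therefore made first, by SNAr of 4-bromo-2,6-dimethoxyphenol on 4-fluorobenzaldehyde, when ring A1 carries no other nucleophile; no flavone is ever O-arylated.
Order of ring formation: rings A1 and B2 are bought and joined (step 1), ring C1 is annulated on aryne 12 (step 7), then ring C2 on aryne 21, which brings in ring A2 (step 11); one BCl3 step then frees four phenols.
The oxygen pattern comes from the building blocks (methyl on O5 and O7 of unit 1, benzyl elsewhere), so neither a selective alkylation of a polyphenol nor an oxidative C–H/O–H coupling is needed.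

Key step: step 7

Assumption: O5 of unit 1 is carried as a methyl ether, because an ether peri to C4=O can be cleaved at the end in the presence of the C7 methyl ether; compounds 1, 2, 9, 10 and 16 are taken as commercial; the target has no stereocenter.

Step 1
Reactants: 1 4-bromo-2,6-dimethoxyphenol; 2 4-fluorobenzaldehyde
Product: 3 4-(4-bromo-2,6-dimethoxyphenoxy)benzaldehyde
Conditions: K2CO3 (1.5 equiv), DMF, 120 °C
Reagents that add atoms: none
Why: Nucleophilic aromatic substitution: the phenoxide of 1 displaces fluoride para to the formyl group of 2, so the hindered C6–O–C4' diaryl ether is formed at the start, when the phenol between the two methoxy groups is the only nucleophile, and the unactivated aryl bromide stays untouched.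

Step 2
Reactants: 3 4-(4-bromo-2,6-dimethoxyphenoxy)benzaldehyde
Product: 4 5-bromo-2-(4-ethynylphenoxy)-1,3-dimethoxybenzene
Conditions: dimethyl (1-diazo-2-oxopropyl)phosphonate (1.3 equiv), K2CO3 (2 equiv), MeOH, 0 °C → rt
Reagents that add atoms: Ohira–Bestmann reagent, dimethyl (1-diazo-2-oxopropyl)phosphonate, COP(=O)(OC)C(=[N+]=[N-])C(C)=O
Why: Seyferth–Gilbert homologation with the Ohira–Bestmann reagent: methanolysis releases the diazomethylphosphonate anion, which olefinates the aldehyde, and loss of N2 with a 1,2-hydrogen shift gives the terminal alkyne under conditions that leave the aryl bromide alone.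

Step 3
Reactants: 4 5-bromo-2-(4-ethynylphenoxy)-1,3-dimethoxybenzene
Product: 5 trimethyl({4-[4-bromo-2,6-dimethoxy-3-(trimethylsilyl)phenoxy]phenyl}ethynyl)silane
Conditions: TMSCl (5 equiv), THF, −78 °C; LiN(i-Pr)2 (2.3 equiv) added slowly; −78 → 0 °C
Reagents that add atoms: chlorotrimethylsilane, C[Si](C)(C)Cl
Why: Deprotonation with in situ silyl trapping: LiN(i-Pr)2 first lithiates the alkyne C–H, which TMSCl caps, and then removes the ring A1 proton that is acidified by both bromine and methoxy (two equivalent sites), and the TMSCl already present silylates this aryllithium before it can lose LiBr.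

Step 4
Reactants: 5 trimethyl({4-[4-bromo-2,6-dimethoxy-3-(trimethylsilyl)phenoxy]phenyl}ethynyl)silane
Product: 7 4-(4-ethynylphenoxy)-3,5-dimethoxy-2-(trimethylsilyl)phenol, via dimethyl arylboronate 6 (not isolated)
Conditions: n-BuLi (1.1 equiv), THF, −78 °C; B(OMe)3 (2 equiv), −78 °C → rt; then MeOH, aq NaOH, 30% H2O2, 0 °C → rt; work-up at pH 6–7
Reagents that add atoms: hydrogen peroxide, OO
Why: Bromine–lithium exchange, borylation and oxidation of the boronate place the hydroxyl group on the carbon that will become C8a, next to the silyl-bearing carbon, and the alkaline methanol of the oxidation also cleaves the alkynyl C–Si bond, whereas the aryl C–Si bond is stable to base.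

Step 5
Reactants: 7 4-(4-ethynylphenoxy)-3,5-dimethoxy-2-(trimethylsilyl)phenol
Product: 8 4-(4-ethynylphenoxy)-3,5-dimethoxy-2-(trimethylsilyl)phenyl trifluoromethanesulfonate
Conditions: Tf2O (1.2 equiv), pyridine (3 equiv), CH2Cl2, 0 °C
Reagents that add atoms: trifluoromethanesulfonic anhydride, O=S(=O)(OS(=O)(=O)C(F)(F)F)C(F)(F)F
Why: O-Sulfonylation of the phenol completes the ortho-silylaryl triflate, the fluoride-triggered aryne precursor, and the terminal alkyne is inert to Tf2O and pyridine.

Step 6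
Reactants: 9 1-(benzyloxy)-4-iodobenzene; 10 propiolic acid
Product: 11 3-[4-(benzyloxy)phenyl]prop-2-ynoic acid
Conditions: PdCl2(PPh3)2 (2.5 mol %), 1,4-bis(diphenylphosphino)butane (5 mol %), DBU (2.2 equiv), DMSO, 30 °C; then 1 M HCl
Reagents that add atoms: none
Why: Copper-free Sonogashira coupling: oxidative addition of the aryl iodide to zerovalent palladium and coupling with the DBU salt of propiolic acid at 30 °C gives the arylpropiolic acid without decarboxylation.

Step 7
Reactants: 8 4-(4-ethynylphenoxy)-3,5-dimethoxy-2-(trimethylsilyl)phenyl trifluoromethanesulfonate; 11 3-[4-(benzyloxy)phenyl]prop-2-ynoic acid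
Product: 14 2-[4-(benzyloxy)phenyl]-6-(4-ethynylphenoxy)-5,7-dimethoxy-4H-chromen-4-one, via aryne 12 (not isolated), via hydroxyaryl ynone 13 (not isolated)
Conditions: 8 (1.0 equiv), 11 (1.3 equiv), CsF (4 equiv), THF, 125 °C, sealed tube
Reagents that add atoms: none
Why: Fluoride removes the silyl group of 8 and triflate leaves to give aryne 12; the cesium carboxylate of 11 adds through oxygen to the aryne carbon that becomes C8a, the aryl anion formed at C4a attacks the adjacent ester carbonyl, and the four-membered alkoxide opens to the ortho-acyl phenoxide 13 (net insertion of the aryne into the C–O bond of the acid, forming C8a–O1 and C4a–C4). The phenoxide then closes ring C1 by 6-endo-dig oxa-Michael addition to the ynone (bond O1–C2), which under basic, metal-free conditions is preferred over 5-exo closure to an aurone. The closest known reaction type is the intermolecular C–O insertion of arynes into carboxylic acids, which with 3-arylpropiolic acids delivers flavones directly. The regiochemistry is secured by the C5 methoxy group beside the aryne bond: its inductive pull distorts the aryne and stabilises the carbanion at C4a, so the nucleophile attacks the remote and less hindered C8a, as with 3-alkoxyarynes in general; the C6 aryloxy and C7 methoxy groups lie further from the aryne bond and should not override this. No stereocenter is formed; the terminal alkyne, the benzyl ether and the diaryl ether have no reactive partner, and the high temperature favours acyl transfer over protonation of the aryl anion.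

Step 8
Reactants: 14 2-[4-(benzyloxy)phenyl]-6-(4-ethynylphenoxy)-5,7-dimethoxy-4H-chromen-4-one
Product: 15 3-[4-({2-[4-(benzyloxy)phenyl]-5,7-dimethoxy-4-oxo-4H-chromen-6-yl}oxy)phenyl]prop-2-ynoic acid
Conditions: CO2 (1 atm), Cs2CO3 (1.5 equiv), AgI (2 mol %), DMF, 50 °C; then 1 M HCl, 0 °C
Reagents that add atoms: carbon dioxide, O=C=O
Why: Silver-catalysed C–H carboxylation of a terminal alkyne: the silver acetylide formed with Cs2CO3 inserts CO2 to give the cesium propiolate, and the flavone, which has no free hydroxyl group, tolerates carbonate in DMF at 50 °C.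

Step 9
Reactants: 16 3,5-bis(benzyloxy)phenol
Product: 17 3,5-bis(benzyloxy)-2-bromophenol
Conditions: NBS (1.0 equiv), i-Pr2NH (10 mol %), CH2Cl2, −78 → 0 °C
Reagents that add atoms: N-bromosuccinimide, O=C1CCC(=O)N1Br
Why: Electrophilic aromatic bromination: with NBS and a catalytic secondary amine in CH2Cl2 at low temperature bromine is delivered ortho to the free hydroxyl group, and the two ortho positions of 16 are equivalent.

Step 10
Reactants: 17 3,5-bis(benzyloxy)-2-bromophenol
Product: 20 3,5-bis(benzyloxy)-2-(trimethylsilyl)phenyl trifluoromethanesulfonate, via aryl silyl ether 18 (not isolated), via lithium silylphenolate 19 (not isolated)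
Conditions: (Me3Si)2NH, THF, 70 °C, then evaporate; n-BuLi (1.1 equiv), THF, −100 °C; Tf2O (1.2 equiv), −100 → −78 °C
Reagents that add atoms: hexamethyldisilazane, C[Si](C)(C)N[Si](C)(C)C; trifluoromethanesulfonic anhydride, O=S(=O)(OS(=O)(=O)C(F)(F)F)C(F)(F)F
Why: O-Silylation, bromine–lithium exchange and retro-Brook rearrangement (1,3 shift of silicon from oxygen to carbon) give the ortho-silyl phenoxide 19, which Tf2O traps as the triflate; the exchange at −100 °C is faster than any reaction at the benzyl ethers.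

Step 11
Reactants: 15 3-[4-({2-[4-(benzyloxy)phenyl]-5,7-dimethoxy-4-oxo-4H-chromen-6-yl}oxy)phenyl]prop-2-ynoic acid; 20 3,5-bis(benzyloxy)-2-(trimethylsilyl)phenyl trifluoromethanesulfonate
Product: 23 2-[4-(benzyloxy)phenyl]-6-{4-[5,7-bis(benzyloxy)-4-oxo-4H-chromen-2-yl]phenoxy}-5,7-dimethoxy-4H-chromen-4-one, via aryne 21 (not isolated), via hydroxyaryl ynone 22 (not isolated)
Conditions: 15 (1.0 equiv), 20 (1.8 equiv), CsF (5 equiv), THF, 125 °C, sealed tube
Reagents that add atoms: none
Why: Same aryne C–O insertion and 6-endo-dig oxa-Michael annulation as in step 7: the C5 benzyloxy group beside the aryne bond of 21 directs the carboxylate oxygen of 15 to C8a and the acyl carbon to C4a, which builds ring C2 and joins ring A2 to the rest of the skeleton.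

Step 12
Reactants: 23 2-[4-(benzyloxy)phenyl]-6-{4-[5,7-bis(benzyloxy)-4-oxo-4H-chromen-2-yl]phenoxy}-5,7-dimethoxy-4H-chromen-4-one
Product: 24 isocryptomerin
Conditions: BCl3 (12 equiv), C6HMe5 (10 equiv), CH2Cl2, −78 °C → rt; MeOH quench
Reagents that add atoms: none
Why: Lewis acid ether cleavage: BCl3 removes the three benzyl groups (pentamethylbenzene traps the benzyl cations) and, through a boron chelate with C4=O, the C5 methyl ether of unit 1, whereas the unchelated C7 methyl ether and the diaryl ether are not cleaved at or below room temperature.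

**Compound list**
1 | 4-bromo-2,6-dimethoxyphenol | COc1cc(Br)cc(OC)c1O | starting material
2 | 4-fluorobenzaldehyde | O=Cc1ccc(F)cc1 | starting material
3 | 4-(4-bromo-2,6-dimethoxyphenoxy)benzaldehyde | COc1cc(Br)cc(OC)c1Oc1ccc(C=O)cc1 | intermediate
4 | 5-bromo-2-(4-ethynylphenoxy)-1,3-dimethoxybenzene | COc1cc(Br)cc(OC)c1Oc1ccc(C#C)cc1 | intermediate
5 | trimethyl({4-[4-bromo-2,6-dimethoxy-3-(trimethylsilyl)phenoxy]phenyl}ethynyl)silane | COc1cc(Br)c([Si](C)(C)C)c(OC)c1Oc1ccc(C#C[Si](C)(C)C)cc1 | intermediate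
6 | dimethyl (3,5-dimethoxy-2-(trimethylsilyl)-4-{4-[(trimethylsilyl)ethynyl]phenoxy}phenyl)boronate | COB(OC)c1cc(OC)c(Oc2ccc(C#C[Si](C)(C)C)cc2)c(OC)c1[Si](C)(C)C | intermediate
7 | 4-(4-ethynylphenoxy)-3,5-dimethoxy-2-(trimethylsilyl)phenol | COc1cc(O)c([Si](C)(C)C)c(OC)c1Oc1ccc(C#C)cc1 | intermediate
8 | 4-(4-ethynylphenoxy)-3,5-dimethoxy-2-(trimethylsilyl)phenyl trifluoromethanesulfonate | COc1cc(OS(=O)(=O)C(F)(F)F)c([Si](C)(C)C)c(OC)c1Oc1ccc(C#C)cc1 | intermediate
9 | 1-(benzyloxy)-4-iodobenzene | Ic1ccc(OCc2ccccc2)cc1 | starting material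
10 | propiolic acid | C#CC(=O)O | starting material
11 | 3-[4-(benzyloxy)phenyl]prop-2-ynoic acid | O=C(O)C#Cc1ccc(OCc2ccccc2)cc1 | intermediate
12 | 4-(4-ethynylphenoxy)-3,5-dimethoxybenzyne (1,2-didehydrobenzene, aryne bond between the future C4a and C8a) | COC1=CC#CC(OC)=C1Oc1ccc(C#C)cc1 | intermediate
13 | 3-[4-(benzyloxy)phenyl]-1-[3-(4-ethynylphenoxy)-6-hydroxy-2,4-dimethoxyphenyl]prop-2-yn-1-one | COc1cc(O)c(C(=O)C#Cc2ccc(OCc3ccccc3)cc2)c(OC)c1Oc1ccc(C#C)cc1 | intermediate
14 | 2-[4-(benzyloxy)phenyl]-6-(4-ethynylphenoxy)-5,7-dimethoxy-4H-chromen-4-one | COc1cc2oc(-c3ccc(OCc4ccccc4)cc3)cc(=O)c2c(OC)c1Oc1ccc(C#C)cc1 | intermediate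
15 | 3-[4-({2-[4-(benzyloxy)phenyl]-5,7-dimethoxy-4-oxo-4H-chromen-6-yl}oxy)phenyl]prop-2-ynoic acid | COc1cc2oc(-c3ccc(OCc4ccccc4)cc3)cc(=O)c2c(OC)c1Oc1ccc(C#CC(=O)O)cc1 | intermediate
16 | 3,5-bis(benzyloxy)phenol | Oc1cc(OCc2ccccc2)cc(OCc2ccccc2)c1 | starting material
17 | 3,5-bis(benzyloxy)-2-bromophenol | Oc1cc(OCc2ccccc2)cc(OCc2ccccc2)c1Br | intermediate
18 | [3,5-bis(benzyloxy)-2-bromophenoxy]trimethylsilane | C[Si](C)(C)Oc1cc(OCc2ccccc2)cc(OCc2ccccc2)c1Br | intermediate
19 | lithium 3,5-bis(benzyloxy)-2-(trimethylsilyl)phenolate | [Li+].[O-]c1cc(OCc2ccccc2)cc(OCc2ccccc2)c1[Si](C)(C)C | intermediate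
20 | 3,5-bis(benzyloxy)-2-(trimethylsilyl)phenyl trifluoromethanesulfonate | C[Si](C)(C)c1c(OCc2ccccc2)cc(OCc2ccccc2)cc1OS(=O)(=O)C(F)(F)F | intermediate
21 | 3,5-bis(benzyloxy)benzyne (1,2-didehydrobenzene) | C1#CC(OCc2ccccc2)=CC(OCc2ccccc2)=C1 | intermediate
22 | 1-[2,4-bis(benzyloxy)-6-hydroxyphenyl]-3-[4-({2-[4-(benzyloxy)phenyl]-5,7-dimethoxy-4-oxo-4H-chromen-6-yl}oxy)phenyl]prop-2-yn-1-one | COc1cc2oc(-c3ccc(OCc4ccccc4)cc3)cc(=O)c2c(OC)c1Oc1ccc(C#CC(=O)c2c(O)cc(OCc3ccccc3)cc2OCc2ccccc2)cc1 | intermediate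
23 | 2-[4-(benzyloxy)phenyl]-6-{4-[5,7-bis(benzyloxy)-4-oxo-4H-chromen-2-yl]phenoxy}-5,7-dimethoxy-4H-chromen-4-one | COc1cc2oc(-c3ccc(OCc4ccccc4)cc3)cc(=O)c2c(OC)c1Oc1ccc(-c2cc(=O)c3c(OCc4ccccc4)cc(OCc4ccccc4)cc3o2)cc1 | intermediate
24 | isocryptomerin, 6-[4-(5,7-dihydroxy-4-oxo-4H-chromen-2-yl)phenoxy]-5-hydroxy-2-(4-hydroxyphenyl)-7-methoxy-4H-chromen-4-one | COc1cc2oc(-c3ccc(O)cc3)cc(=O)c2c(O)c1Oc1ccc(-c2cc(=O)c3c(O)cc(O)cc3o2)cc1 | target

Total step count: 12. Longest linear sequence: 9 steps (steps 1, 2, 3, 4, 5, 7, 8, 11, 12).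

**Steps most likely to fail**

Step 7. The aryl anion may be protonated before acyl transfer, so that only O-arylation of the acid occurs. It may also add to the alkyne carbon of the propiolate and lead to a 4-arylcoumarin, the carboxylate may attack the wrong aryne carbon, or the acid may lose CO2 at 125 °C.

The fallback sets out from 5 and comes back at 14. Bromine–lithium exchange and borylation as in step 4 (through 6), followed by a buffered oxidation (NaBO3·4H2O, THF–H2O) that spares the alkynyl silane, would give 3,5-dimethoxy-2-(trimethylsilyl)-4-{4-[(trimethylsilyl)ethynyl]phenoxy}phenol F1. ipso-Iododesilylation (ICl, CH2Cl2, −78 °C) would give 2-iodo-3,5-dimethoxy-4-{4-[(trimethylsilyl)ethynyl]phenoxy}phenol F2. Carbonylative Sonogashira annulation of F2 with commercial 1-(benzyloxy)-4-ethynylbenzene F3 (PdCl2(PPh3)2, CO 1 atm, Et2NH, DMF, 60 °C) would pass through 3-[4-(benzyloxy)phenyl]-1-(6-hydroxy-2,4-dimethoxy-3-{4-[(trimethylsilyl)ethynyl]phenoxy}phenyl)prop-2-yn-1-one F4. Amine-promoted closure would give 2-[4-(benzyloxy)phenyl]-5,7-dimethoxy-6-{4-[(trimethylsilyl)ethynyl]phenoxy}-4H-chromen-4-one F5, and K2CO3 in MeOH would then remove the alkynyl silyl group to give 14.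

Step 11. The same losses as in step 7 may occur on a larger and less soluble cesium carboxylate, and 15 may lose CO2 before it meets the aryne.

The fallback sets out from 14 (it bypasses steps 8 to 10) and comes back at 23. Iodination of 16 (N-iodosuccinimide, CH2Cl2, −78 °C) would give 3,5-bis(benzyloxy)-2-iodophenol F6. Palladium-catalysed carbonylative annulation of the terminal alkyne 14 with F6 (PdCl2(PPh3)2, CO 1 atm, Et2NH, DMF, 60 °C) would form the ynone 22, which should close to 23 under the amine conditions.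

Step 3. A second silylation may occur at the other position beside bromine, or the lithiated ring may lose LiBr or let bromine migrate before the silyl chloride traps it.

The fallback sets out from 4 and comes back at 7. Bromine–lithium exchange (n-BuLi, 2.1 equiv, the first for the alkyne C–H) and B(OMe)3 would give dimethyl [4-(4-ethynylphenoxy)-3,5-dimethoxyphenyl]boronate F7, which H2O2 and NaOH would oxidise to 4-(4-ethynylphenoxy)-3,5-dimethoxyphenol F8. Bromination ortho to the hydroxyl group (NBS, CH2Cl2, −78 °C; two equivalent sites) would give 2-bromo-4-(4-ethynylphenoxy)-3,5-dimethoxyphenol F9. O-Silylation with (Me3Si)2NH would give [2-bromo-4-(4-ethynylphenoxy)-3,5-dimethoxyphenoxy]trimethylsilane F10, and n-BuLi (2.1 equiv, −100 °C) would then trigger the retro-Brook shift to give 7 after NH4Cl work-up.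

**Further compounds**
F1 | step 7 | 3,5-dimethoxy-2-(trimethylsilyl)-4-{4-[(trimethylsilyl)ethynyl]phenoxy}phenol | COc1cc(O)c([Si](C)(C)C)c(OC)c1Oc1ccc(C#C[Si](C)(C)C)cc1
F2 | step 7 | 2-iodo-3,5-dimethoxy-4-{4-[(trimethylsilyl)ethynyl]phenoxy}phenol | COc1cc(O)c(I)c(OC)c1Oc1ccc(C#C[Si](C)(C)C)cc1
F3 | step 7 | 1-(benzyloxy)-4-ethynylbenzene | C#Cc1ccc(OCc2ccccc2)cc1
F4 | step 7 | 3-[4-(benzyloxy)phenyl]-1-(6-hydroxy-2,4-dimethoxy-3-{4-[(trimethylsilyl)ethynyl]phenoxy}phenyl)prop-2-yn-1-one | COc1cc(O)c(C(=O)C#Cc2ccc(OCc3ccccc3)cc2)c(OC)c1Oc1ccc(C#C[Si](C)(C)C)cc1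
F5 | step 7 | 2-[4-(benzyloxy)phenyl]-5,7-dimethoxy-6-{4-[(trimethylsilyl)ethynyl]phenoxy}-4H-chromen-4-one | COc1cc2oc(-c3ccc(OCc4ccccc4)cc3)cc(=O)c2c(OC)c1Oc1ccc(C#C[Si](C)(C)C)cc1
F6 | step 11 | 3,5-bis(benzyloxy)-2-iodophenol | Oc1cc(OCc2ccccc2)cc(OCc2ccccc2)c1I
F7 | step 3 | dimethyl [4-(4-ethynylphenoxy)-3,5-dimethoxyphenyl]boronate | COB(OC)c1cc(OC)c(Oc2ccc(C#C)cc2)c(OC)c1
F8 | step 3 | 4-(4-ethynylphenoxy)-3,5-dimethoxyphenol | COc1cc(O)cc(OC)c1Oc1ccc(C#C)cc1
F9 | step 3 | 2-bromo-4-(4-ethynylphenoxy)-3,5-dimethoxyphenol | COc1cc(O)c(Br)c(OC)c1Oc1ccc(C#C)cc1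
F10 | step 3 | [2-bromo-4-(4-ethynylphenoxy)-3,5-dimethoxyphenoxy]trimethylsilane | COc1cc(O[Si](C)(C)C)c(Br)c(OC)c1Oc1ccc(C#C)cc1
A1 | direct plan | apigenin | O=c1cc(-c2ccc(O)cc2)oc2cc(O)cc(O)c12
A2 | direct plan | genkwanin | COc1cc(O)c2c(=O)cc(-c3ccc(O)cc3)oc2c1
A3 | direct plan | 4'-O-benzylgenkwanin | COc1cc(O)c2c(=O)cc(-c3ccc(OCc4ccccc4)cc3)oc2c1
A4 | direct plan | 7-O-benzylapigenin | O=c1cc(-c2ccc(O)cc2)oc2cc(OCc3ccccc3)cc(O)c12
A5 | direct plan | di-O-benzylisocryptomerin | COc1cc2oc(-c3ccc(OCc4ccccc4)cc3)cc(=O)c2c(O)c1Oc1ccc(-c2cc(=O)c3c(O)cc(OCc4ccccc4)cc3o2)cc1
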